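## Analysis of the target

The target 21 is a daucane sesquiterpenoid: a cyclopentane (ring A, C1–C5) trans-fused through C1–C5 to a cycloheptane (ring B, C1 and C5–C10). It carries a methyl group on C1 (C15), an isopropyl group on C4, an exocyclic methylene (C14) on C8 and a vanillate ester on O6. Daucane numbering is used throughout and β means the face of the C1 methyl group. There are five stereocentres, (1R,4R,5S,6S,9S): the quaternary C1, the tertiary carbinol C4 (β-OH, α-isopropyl), the ring-fusion methine C5 (α-H), the acyloxy carbon C6 (α-O) and the allylic carbinol C9 (α-OH). C1, C5 and C4 are contiguous, the C4 oxygen sits on the more hindered face cis to the C1 methyl, and O6 and O9 lie on the opposite face together with H5. Sensitive groups are the free phenol, the aryl ester on a hindered secondary alcohol, the tertiary alcohol (β to any C6 carbonyl used on the way, so open to elimination or retro-aldol cleavage) and the 1,1-disubstituted alkene with its allylic alcohol. The difficulty is twofold: an enantioselective seven–five skeleton with a quaternary centre, and oxygen at C4, C6 and C9 with defined configuration on a frame in which several allylic positions compete. The plan rests on one observation: C1–C15 are an unrearranged head-to-tail farnesyl chain that lacks only the C1–C10 bond (closing ring B at the methyl-bearing quaternary carbon) and the C4–C5 bond (closing ring A at the isopropyl-bearing carbon). All oxygen can then be introduced from the two alkenes, C4=C5 and C8=C9, that such a cyclisation leaves behind.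

## Retrosynthetic reasoning

**21 ⇒ 20.** The phenol is unmasked last by cutting an O–Si bond. A free phenol would compete in the acylation and would be deprotonated by the aluminium amide used late in the route, so it is carried as the aryl silyl ether 20.

**20 ⇒ 19.** The C8=C14 methylene next to the C9 carbinol is the signature of a base-induced epoxide-to-allylic-alcohol isomerisation, so 20 is traced to the 8α,9α-epoxide 19. The C9–O bond is not touched, so C9 takes its configuration from the epoxide face. The forward step must take a proton from the C14 methyl and not from C7 or C10.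

**19 ⇒ 14 + 17.** The ester C–O bond at O6 is cut to give epoxy diol 14 and the protected acid 17. The tertiary C4 hydroxyl needs no protection because it does not acylate. Acid 17 comes from vanillic acid 15 through the bis-silyl compound 16.

**14 ⇒ 13.** The epoxide oxygen is removed to leave the C8=C9 alkene of diol 13. This is placed before the acylation because the free 6α-hydroxyl is the one element that can deliver oxygen to the α face of C8=C9.

**13 ⇒ 12.** The C6–H bond is cut to give hydroxy ketone 12. The forward step needs hydride on the β face of C6, the face that an external reagent avoids, so it must be delivered internally from the C4 oxygen.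

**12 ⇒ 11.** The C5–H bond is traced to the C5–O bond of epoxy ketone 11, cleaved by single-electron reduction. The C4–O bond survives, so C4 takes its configuration from the epoxide, and C5 is set by protonation of the enolate.

**11 ⇒ 10 ⇒ 9.** Epoxy ketone 11 comes from epoxy alcohol 10 by oxidation, and 10 from allylic alcohol 9 by hydroxyl-directed epoxidation. A 6β-hydroxyl is used to carry oxygen to the β face of C4=C5, which an undirected reagent cannot be relied on to choose.

**9 ⇒ 8.** The carbinol is traced to dienone 8. The reduction is reagent-controlled, because the configuration at C6 steers everything that follows at C4, C5 and finally C6 itself.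

**8 ⇒ 7 ⇒ 5.** Direct allylic oxidation of hydrocarbon 5 would have to choose among C3, C6, C7, C10, C11 and C14. Instead the oxygen of 8 is traced by an oxidative [3,3] transposition to the tertiary allylic alcohol 7. Alcohol 7 comes from 5 by an ene-type photo-oxygenation of the more electron-rich tetrasubstituted alkene, through hydroperoxide 6.

**5 ⇒ 3.** This is the key disconnection: the C1–C10 and C4–C5 bonds of daucene 5 are cut, which opens both rings and returns the acyclic diphosphate 3. The forward reaction must fold the chain in one mode, set C1 and end by loss of H5; a terpene cyclase does this through the enzyme-bound tertiary diphosphate 4.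

**3 ⇒ 2 ⇒ 1.** The diphosphate is cut at C–O to farnesyl chloride 2, which comes from farnesol 1.

## Alternatives that were turned down

**Alternative 1:** Ring B is cut at C7–C8 and C1–C10, giving the cyclopentenyl 2-silyloxydiene A1 and the siloxy vinyldiazoacetate A2. Forward, a chiral dirhodium tetracarboxylate forms the vinylcarbenoid from A2, which cyclopropanates the terminal alkene of A1 (C7–C8); the cis-divinylcyclopropane then undergoes Cope rearrangement (C1–C10) to cycloheptadiene A3.
- For: it is fully chemical and the quaternary centre is catalyst-controlled. A3 already has oxygen at C4, C6 and C9, the three positions oxygenated in the target, and its ester carbon can become C14. On the placement of oxygen it is clearly stronger than the chosen route.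
- Against: the Cope step must create quaternary C1 from a fully substituted, ketal-flanked diene terminus, where both the cis selectivity of the cyclopropanation and the enantioselectivity are uncertain. The two silyl enol ethers of A3 must be told apart, C5 must still be set by protonation, and the isopropyl group must be added to a hindered, enolisable C4 ketone. A1 and A2 each need several steps.
- Comparison: the chosen route gets the whole C15 skeleton and C1 in one step from a commodity alcohol and pays for it with a hydrocarbon that must be oxidised. In place of pre-installed oxygen it offers a relay (O6 → O4 → H5 → H6) in which each stereochemical decision is made intramolecularly.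

**Alternative 2:** Ring A is cut at C1–C2 and C4–C5, giving the chiral cycloheptenone A4 and the allenylsilane A5. Forward, a Danheiser annulation under a strong titanium Lewis acid gives A6: conjugate attack of the allene CH2 terminus at C1, silyl shift, and enolate closure at C4.
- For: it is convergent, forms ring A with the isopropyl group and C1 in one operation, and delivers the C6 ketone and an oxygen at C9. No enzyme is needed, which is a real advantage in availability.
- Against: addition to a β-methyl enone to make a quaternary carbon is the least favourable case for this annulation. The only control element for C1 is the remote C9 silyloxy group. A6 is cis-fused, its C9 oxygen is on the β face (opposite to the target), C4 is an alkene carbon that must be hydrated regioselectively and on the β face, and C14 is missing.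
- Comparison: more steps after the key step than the chosen route, with several unsolved selectivity problems. The chosen route has one large uncertainty concentrated in the cyclase.

**Alternative 3:** The C1–C5 bond is cut, giving the ten-membered enedione A7. Forward, base forms the C5 enolate of the C6 ketone and it adds across the ring to C1 of the C9 enone, closing both rings to A8.
- For: the C4 carbinol is made in an open-chain setting where asymmetric methods are reliable, and the step gives the trans ring fusion with ketones at C6 and C9. On the C1/C5/C4 relationship it is more direct than the chosen route, which spends four steps on it.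
- Against: A7 needs a long linear synthesis and a medium-ring closure. The required C5 enolate competes with C7 and with enolisation next to C9, and it can expel the β-silyloxy group. The facial selectivity depends on the conformation of a ten-membered ring, and C14 is absent.
- Comparison: the chosen route reaches the bicyclic skeleton in three steps and leaves the stereochemical work to well-precedented directed reactions.

Key step: step 3

Remarks on assumptions:
- A cyclase that releases the 1R enantiomer of 5 is assumed to be obtainable by selection among daucane-forming synthases or by engineering.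
- The tertiary diphosphate 4 stays in the active site; its C3 configuration is fixed by the enzyme and is left unspecified.
- Compounds 6 and 7 are used as C4 epimer mixtures, because C4 becomes trigonal again in 8.

## Route

Step 1
Reactants: 1 (2E,6E)-farnesol
Product: 2 (2E,6E)-farnesyl chloride
Conditions: NCS, Me2S, CH2Cl2, −40 °C to 0 °C
Reagents that add atoms: N-chlorosuccinimide, O=C1CCC(=O)N1Cl
Why: Corey–Kim chlorination; the alkoxysulfonium salt of the primary allylic alcohol is displaced by chloride in an SN2 sense, so neither allylic transposition nor loss of the 2E geometry is expected.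

Step 2
Reactants: 2 (2E,6E)-farnesyl chloride
Product: 3 (2E,6E)-farnesyl diphosphate (handled as its tris-ammonium salt)
Conditions: (n-Bu4N)3HP2O7, MeCN, rt; then Dowex 50WX8 (NH4+ form), aq. NH4HCO3/i-PrOH; lyophilise
Reagents that add atoms: tris(tetrabutylammonium) hydrogen diphosphate, CCCC[N+](CCCC)(CCCC)CCCC.CCCC[N+](CCCC)(CCCC)CCCC.CCCC[N+](CCCC)(CCCC)CCCC.OP(=O)([O-])OP(=O)([O-])[O-]
Why: Direct SN2 diphosphorylation of a primary allylic chloride by the diphosphate trianion in dry acetonitrile; cation exchange gives the water-soluble ammonium salt that the enzyme accepts.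

Step 3
Reactants: 3 (2E,6E)-farnesyl diphosphate
Product: 5 (1R)-dauca-4,8-diene (daucene), via (6E)-nerolidyl diphosphate 4 (not isolated)
Conditions: recombinant (1R)-daucene synthase (class 1 sesquiterpene cyclase, expressed in E. coli), MgCl2 (10 mM), HEPES pH 7.5, glycerol, DTT, n-pentane overlay, 30 °C
Reagents that add atoms: none
Why: The Mg2+-bound diphosphate of 3 ionises in the aspartate-rich pocket; because the former farnesyl 2,3-alkene must become the cis C8=C9 bond of a seven-membered ring, the ion pair first collapses to tertiary diphosphate 4, rotates about that bond and re-ionises to the cisoid allyl cation. Its CH2 terminus (C10) is attacked by C1 of the central alkene in a 7-endo closure of ring B; this closure is anti-Markovnikov and is viable only because the distal alkene bonds through C4 to C5 at the same time in a 5-exo closure of ring A, which puts the charge on the tertiary isopropyl carbon C11. A 1,2-hydride shift from C4 to C11 and loss of H5 to the bound diphosphate give the tetrasubstituted C4=C5 alkene. The closest known reaction type is the cation–olefin bicyclisation of farnesyl diphosphate by terpene synthases that release daucane dienes and carotol. The one new stereocentre, C1, is set when C10 adds to one face of the central E alkene, and that face is fixed by the chiral contour in which the active site holds the chain, not by the achiral substrate. The step needs one folding mode out of the competing six-, ten- and eleven-membered closures and one terminating event (loss of H5 instead of water capture or loss of another proton); the substrate supplies only the E geometry and the 1,5-spacing of its alkenes, and the rest depends on the choice of enzyme.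

Step 4
Reactants: 5 (1R)-dauca-4,8-diene
Product: 7 (1R)-dauca-5,8-dien-4-ol (both C4 epimers), via (1R)-4-hydroperoxydauca-5,8-diene 6 (not isolated)
Conditions: O2, white LED, tetraphenylporphyrin (cat.), CH2Cl2, −30 °C, stopped when 5 is consumed; then PPh3, −30 °C to rt
Reagents that add atoms: dioxygen (as singlet oxygen), O=O
Why: Schenck ene reaction followed by phosphine reduction; singlet oxygen attacks the tetrasubstituted C4=C5 alkene much faster than the trisubstituted C8=C9 alkene. It should bond to C4, remote from quaternary C1, and take H6 from the methylene geminal to that bulky carbon (large-group effect), the isopropyl methine being a poor donor.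

Step 5
Reactants: 7 (1R)-dauca-5,8-dien-4-ol
Product: 8 (1R)-dauca-4,8-dien-6-one
Conditions: pyridinium chlorochromate (C5H5NH[CrO3Cl]), SiO2, CH2Cl2, rt
Reagents that add atoms: pyridinium chlorochromate, [O-][Cr](=O)(=O)Cl.c1cc[nH+]cc1
Why: Babler–Dauben oxidative transposition; the chromate ester of the tertiary allylic alcohol undergoes [3,3] shift to the secondary C6 chromate, which is oxidised to the ketone, so oxygen moves regiospecifically from C4 to C6 and the C4=C5 alkene is restored. The regioisomeric alcohol from step 4 would give a cyclopentenone that is separated here.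

Step 6
Reactants: 8 (1R)-dauca-4,8-dien-6-one
Product: 9 (1R,6R)-dauca-4,8-dien-6-ol (6β-OH)
Conditions: (S)-2-methyl-CBS-oxazaborolidine (0.2 equiv), catecholborane, toluene, −78 °C; aqueous work-up
Reagents that add atoms: none
Why: Corey–Bakshi–Shibata reduction; the fully substituted alkenyl carbon C5 is the large and the C7 methylene the small substituent, so the (S)-catalyst (the one that gives (R)-1-phenylethanol from acetophenone) delivers hydride to the α face and gives the 6R alcohol. The substrate's own bias (hydride anti to the axial-like C1 methyl) points the same way, and catecholborane at −78 °C leaves both alkenes alone.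

Step 7
Reactants: 9 (1R,6R)-dauca-4,8-dien-6-ol
Product: 10 (1R,4R,5S,6R)-4,5-epoxydauc-8-en-6-ol (4β,5β-epoxide)
Conditions: VO(acac)2 (5 mol %), t-BuOOH (1.2 equiv, decane solution), CH2Cl2, 0 °C
Reagents that add atoms: tert-butyl hydroperoxide, CC(C)(C)OO
Why: Hydroxyl-directed vanadium-catalysed epoxidation; the 6β-alkoxide binds vanadium and oxygen is delivered to the same face of C4=C5, which places the C4 oxygen cis to the C1 methyl against the steric bias. The allylic tetrasubstituted alkene should react faster than the homoallylic trisubstituted C8=C9 alkene.

Step 8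
Reactants: 10 (1R,4R,5S,6R)-4,5-epoxydauc-8-en-6-ol
Product: 11 (1R,4R,5R)-4,5-epoxydauc-8-en-6-one
Conditions: Dess–Martin periodinane, NaHCO3, CH2Cl2, 0 °C to rt
Reagents that add atoms: none
Why: Dess–Martin oxidation of a hindered secondary alcohol under buffered conditions; the epoxide is not touched and the β,γ-alkene is not moved into conjugation at neutral pH.

Step 9
Reactants: 11 (1R,4R,5R)-4,5-epoxydauc-8-en-6-one
Product: 12 (1R,4R,5R)-4-hydroxydauc-8-en-6-one (4β-OH, 5α-H)
Conditions: SmI2 (2.5 equiv), THF–MeOH, −78 °C; pH 7 buffer
Reagents that add atoms: none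
Why: Single-electron reductive cleavage of an α,β-epoxy ketone; the ketyl expels the C5–O bond, the C4–O bond and its β configuration stay, and the samarium enolate is protonated at C5. Protonation from the α face (the β face carries the C1 methyl and the metal-bound C4 alkoxide) gives the trans-fused ketone, which should also be the more stable epimer because C6 is then trans to the isopropyl group and hydrogen-bonded to the cis C4 hydroxyl.

Step 10
Reactants: 12 (1R,4R,5R)-4-hydroxydauc-8-en-6-one
Product: 13 (1R,4R,5S,6S)-dauc-8-ene-4,6-diol (4β,6α-diol)
Conditions: Me4NBH(OAc)3 (5 equiv), MeCN–AcOH 1:1, −25 °C to 0 °C; aqueous work-up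
Reagents that add atoms: none
Why: Saksena–Evans hydroxyl-directed reduction; the C4 hydroxyl exchanges onto boron and hydride is delivered intramolecularly to the β face of the C6 carbonyl, the face on which O4 sits, giving the 6α alcohol. The free reagent reduces ketones too slowly for external α-face attack to compete.

Step 11
Reactants: 13 (1R,4R,5S,6S)-dauc-8-ene-4,6-diol
Product: 14 (1R,4R,5S,6S,8R,9S)-8,9-epoxydaucane-4,6-diol (8α,9α-epoxide)
Conditions: VO(acac)2 (5 mol %), t-BuOOH (1.5 equiv), CH2Cl2, 0 °C to rt
Reagents that add atoms: tert-butyl hydroperoxide, CC(C)(C)OO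
Why: Vanadium-catalysed epoxidation directed by the homoallylic 6α-hydroxyl, which delivers oxygen to the α face of C8=C9 (syn to O6, anti to the C1 methyl); the tertiary C4 hydroxyl is too remote and on the other face.

Step 12
Reactants: 15 vanillic acid
Product: 17 4-(tert-butyldimethylsilyloxy)-3-methoxybenzoic acid, via bis-silylated vanillic acid 16 (not isolated)
Conditions: TBSCl (2.5 equiv), imidazole, DMF, rt; then AcOH–THF–H2O, rt
Reagents that add atoms: tert-butyldimethylsilyl chloride, CC(C)(C)[Si](C)(C)Cl
Why: Silylation of both acidic groups, then selective hydrolysis of the labile silyl ester under mild aqueous acid; the aryl silyl ether blocks the phenol during acylation and the aluminium amide step.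

Step 13
Reactants: 14 (1R,4R,5S,6S,8R,9S)-8,9-epoxydaucane-4,6-diol; 17 4-(tert-butyldimethylsilyloxy)-3-methoxybenzoic acid
Product: 19 (1R,4R,5S,6S,8R,9S)-8,9-epoxy-4-hydroxydaucan-6-yl 4-(tert-butyldimethylsilyloxy)-3-methoxybenzoate, via mixed trichlorobenzoic anhydride 18 (not isolated)
Conditions: 17, 2,4,6-trichlorobenzoyl chloride, Et3N, toluene, rt; then 14, DMAP, rt to 40 °C
Reagents that add atoms: none
Why: Yamaguchi esterification; the mixed anhydride passes the aroyl group through the acylpyridinium ion to the hindered secondary 6α-hydroxyl. The tertiary C4 hydroxyl does not acylate and the epoxide is inert to the amine bases.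

Step 14
Reactants: 19 (1R,4R,5S,6S,8R,9S)-8,9-epoxy-4-hydroxydaucan-6-yl 4-(tert-butyldimethylsilyloxy)-3-methoxybenzoate
Product: 20 (1R,4R,5S,6S,9S)-4,9-dihydroxydauc-8(14)-en-6-yl 4-(tert-butyldimethylsilyloxy)-3-methoxybenzoate
Conditions: Et2Al(TMP) (5 equiv; from 2,2,6,6-tetramethylpiperidine, n-BuLi, Et2AlCl), toluene, 0 °C; aq. KNaC4H4O6 (potassium sodium tartrate)
Reagents that add atoms: none
Why: Base-induced isomerisation of an epoxide to an allylic alcohol; aluminium binds the epoxide oxygen and the hindered amide removes a syn proton from the least hindered β position, the C14 methyl, with cleavage of the tertiary C8–O bond, so the C9–O bond and its α configuration are untouched. The amide is non-nucleophilic and the aroyl ester has no α-protons, so the ester should survive; one equivalent of reagent is consumed by the C4 hydroxyl.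

Step 15
Reactants: 20 (1R,4R,5S,6S,9S)-4,9-dihydroxydauc-8(14)-en-6-yl 4-(tert-butyldimethylsilyloxy)-3-methoxybenzoate
Product: 21 (1R,4R,5S,6S,9S)-4,9-dihydroxydauc-8(14)-en-6-yl 4-hydroxy-3-methoxybenzoate (target)
Conditions: TBAF (1.1 equiv), AcOH (1.2 equiv), THF, 0 °C
Reagents that add atoms: none
Why: Fluoride cleavage of an aryl silyl ether, which is far more labile than the ester or the alcohols; acetic acid buffers the phenoxide so that the C6 ester neither migrates nor hydrolyses.

## Compound list

1 | (2E,6E)-farnesol | CC(C)=CCC/C(C)=C/CC/C(C)=C/CO | starting material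
2 | (2E,6E)-farnesyl chloride | CC(C)=CCC/C(C)=C/CC/C(C)=C/CCl | intermediate
3 | (2E,6E)-farnesyl diphosphate (handled as tris-ammonium salt) | CC(C)=CCC/C(C)=C/CC/C(C)=C/COP(=O)(O)OP(=O)(O)O | intermediate
4 | (6E)-nerolidyl diphosphate (enzyme-bound; C3 set by the enzyme, unspecified) | CC(C)=CCC/C(C)=C/CCC(C)(C=C)OP(=O)(O)OP(=O)(O)O | intermediate
5 | (1R)-dauca-4,8-diene (daucene) | CC1=CC[C@@]2(C)CCC(C(C)C)=C2CC1 | intermediate
6 | (1R)-4-hydroperoxydauca-5,8-diene (C4 epimers) | CC1=CC[C@@]2(C)CCC(OO)(C(C)C)C2=CC1 | intermediate
7 | (1R)-dauca-5,8-dien-4-ol (C4 epimers) | CC1=CC[C@@]2(C)CCC(O)(C(C)C)C2=CC1 | intermediate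
8 | (1R)-dauca-4,8-dien-6-one | CC1=CC[C@@]2(C)CCC(C(C)C)=C2C(=O)C1 | intermediate
9 | (1R,6R)-dauca-4,8-dien-6-ol (6β-OH) | CC1=CC[C@@]2(C)CCC(C(C)C)=C2[C@H](O)C1 | intermediate
10 | (1R,4R,5S,6R)-4,5-epoxydauc-8-en-6-ol (4β,5β-epoxide, 6β-OH) | CC=1C[C@@H](O)[C@@]2(O3)[C@](C)(CC[C@@]23C(C)C)CC1 | intermediate
11 | (1R,4R,5R)-4,5-epoxydauc-8-en-6-one (4β,5β-epoxide) | CC=1CC(=O)[C@@]2(O3)[C@](C)(CC[C@@]23C(C)C)CC1 | intermediate
12 | (1R,4R,5R)-4-hydroxydauc-8-en-6-one (4β-OH, 5α-H) | CC=1CC(=O)[C@@H]2[C@](C)(CC[C@@]2(O)C(C)C)CC1 | intermediate
13 | (1R,4R,5S,6S)-dauc-8-ene-4,6-diol (4β,6α) | CC=1C[C@H](O)[C@@H]2[C@](C)(CC[C@@]2(O)C(C)C)CC1 | intermediate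
14 | (1R,4R,5S,6S,8R,9S)-8,9-epoxydaucane-4,6-diol (8α,9α-epoxide) | C[C@@]12C[C@H](O)[C@@H]3[C@](C)(CC[C@@]3(O)C(C)C)C[C@@H]1O2 | intermediate
15 | vanillic acid | COc1cc(C(=O)O)ccc1O | starting material
16 | tert-butyldimethylsilyl 4-(tert-butyldimethylsilyloxy)-3-methoxybenzoate | COc1cc(C(=O)O[Si](C)(C)C(C)(C)C)ccc1O[Si](C)(C)C(C)(C)C | intermediate
17 | 4-(tert-butyldimethylsilyloxy)-3-methoxybenzoic acid | COc1cc(C(=O)O)ccc1O[Si](C)(C)C(C)(C)C | intermediate
18 | 4-(tert-butyldimethylsilyloxy)-3-methoxybenzoic 2,4,6-trichlorobenzoic anhydride | COc1cc(C(=O)OC(=O)c2c(Cl)cc(Cl)cc2Cl)ccc1O[Si](C)(C)C(C)(C)C | intermediate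
19 | (1R,4R,5S,6S,8R,9S)-8,9-epoxy-4-hydroxydaucan-6-yl 4-(tert-butyldimethylsilyloxy)-3-methoxybenzoate | C[C@@]12C[C@H](OC(=O)c4ccc(O[Si](C)(C)C(C)(C)C)c(OC)c4)[C@@H]3[C@](C)(CC[C@@]3(O)C(C)C)C[C@@H]1O2 | intermediate
20 | (1R,4R,5S,6S,9S)-4,9-dihydroxydauc-8(14)-en-6-yl 4-(tert-butyldimethylsilyloxy)-3-methoxybenzoate | C=C1C[C@H](OC(=O)c2ccc(O[Si](C)(C)C(C)(C)C)c(OC)c2)[C@@H]2[C@](C)(CC[C@@]2(O)C(C)C)C[C@@H]1O | intermediate
21 | (1R,4R,5S,6S,9S)-4,9-dihydroxydauc-8(14)-en-6-yl 4-hydroxy-3-methoxybenzoate | C=C1C[C@H](OC(=O)c2ccc(O)c(OC)c2)[C@@H]2[C@](C)(CC[C@@]2(O)C(C)C)C[C@@H]1O | target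

## Step count and least certain steps

Total: 15 steps (14 on the terpenoid line, 1 for the acid component). Longest linear sequence: 14 steps (1 to 21 through steps 1–11 and 13–15).

**Step 3 (key step).** The enzyme may fold the chain in another mode, quench the final cation with water, show low turnover through product inhibition, or belong to the wrong C1 series. Fallback, from 3 back to 5: incubate 3 under the same buffer conditions with a carotol synthase, the most common daucane-forming cyclase type, to give carotol F1 (drawn in the required C1 series). Then dehydrate F1 with SOCl2 and pyridine at 0 °C; anti elimination of H4 with the C5 hydroxyl gives 5.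

**Step 4.** Hydrogen abstraction may occur at C3 (or C11) instead of C6 and put the oxygen on C5, or the C8=C9 alkene may be over-oxidised on long irradiation. Fallback, from 5 back to 7: epoxidise the tetrasubstituted alkene chemoselectively with one equivalent of mCPBA (NaHCO3, CH2Cl2, −20 °C) to give (1R)-4,5-epoxydauc-8-ene F2; either epoxide face serves. Then open F2 with Et2Al(TMP) in toluene at 0 °C. Selection there is by steric access of the amide to a syn β-proton, a different rule from the ene reaction, and H6 on the flexible seven-membered ring is the most accessible; the alkoxide stays on C4 and gives 7.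

**Step 9.** The samarium enolate may be protonated on the β face by metal-bound methanol and give the cis-fused C5 epimer, or the aldolate may eliminate or undergo retro-aldol cleavage on warming. Fallback, from 11 back to 12: carry out the same cleavage with a cold buffered quench and accept the cis-fused ketone (1R,4R,5S)-4-hydroxydauc-8-en-6-one F3. Then set C5 under thermodynamic control by equilibrating F3 through its enol with catalytic DBU in toluene at room temperature; the trans-fused 12 is expected to be favoured because C6 is then trans to the isopropyl group.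

**Step 10.** Ligand exchange of the hindered tertiary hydroxyl onto boron may fail, leaving starting material or slow undirected reduction to the 6β alcohol. Fallback, from 12 back to 13: silylate O4 with chlorodiisopropylsilane (imidazole, DMAP, DMF) to the hydridosilyl ether F4. Catalytic SnCl4 in CH2Cl2 at −78 °C then effects intramolecular hydrosilylation of the C6 ketone to the cyclic silylene acetal F5; the covalent tether forces hydride onto the β face. HF·pyridine cleaves F5 to 13.

**Step 14.** The aluminium amide may attack the ester, remove a proton from C7 or C10, or the aluminium alkoxide of O4 may open the activated epoxide across the ring. Fallback, from 14 to 21: isomerise the epoxide before acylation by treating 14 with excess Et2Al(TMP) to give (1R,4R,5S,6S,9S)-dauc-8(14)-ene-4,6,9-triol F6. Silylate its less hindered allylic 9-hydroxyl (Et3SiCl, imidazole, −20 °C) to the 9-O-triethylsilyl ether F7. Acylate O6 with 17 under the conditions of step 13 to give the bis-silyl ester F8, and remove both silyl groups with TBAF and AcOH to reach 21.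

## Further compounds

F1 | step 3 | carotol (dauc-8-en-5-ol; hydroxyl, isopropyl and C1 methyl on one face) | CC1=CC[C@@]2(C)CC[C@H](C(C)C)[C@@]2(O)CC1
F2 | step 4 | (1R)-4,5-epoxydauc-8-ene (drawn as the α-epoxide) | CC=1CC[C@]2(O3)[C@](C)(CC[C@]23C(C)C)CC1
F3 | step 9 | (1R,4R,5S)-4-hydroxydauc-8-en-6-one (5β-H, cis-fused) | CC=1CC(=O)[C@H]2[C@](C)(CC[C@@]2(O)C(C)C)CC1
F4 | step 10 | (1R,4R,5R)-4-(diisopropylsilyloxy)dauc-8-en-6-one | CC=1CC(=O)[C@@H]2[C@](C)(CC[C@@]2(O[SiH](C(C)C)C(C)C)C(C)C)CC1
F5 | step 10 | (1R,4R,5S,6S)-4,6-O-(diisopropylsilylene)dauc-8-ene-4,6-diol | CC=1C[C@H](O[Si]4(C(C)C)C(C)C)[C@@H]2[C@](C)(CC[C@@]2(O4)C(C)C)CC1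
F6 | step 14 | (1R,4R,5S,6S,9S)-dauc-8(14)-ene-4,6,9-triol | C=C1C[C@H](O)[C@@H]2[C@](C)(CC[C@@]2(O)C(C)C)C[C@@H]1O
F7 | step 14 | (1R,4R,5S,6S,9S)-9-(triethylsilyloxy)dauc-8(14)-ene-4,6-diol | C=C1C[C@H](O)[C@@H]2[C@](C)(CC[C@@]2(O)C(C)C)C[C@@H]1O[Si](CC)(CC)CC
F8 | step 14 | (1R,4R,5S,6S,9S)-4-hydroxy-9-(triethylsilyloxy)dauc-8(14)-en-6-yl 4-(tert-butyldimethylsilyloxy)-3-methoxybenzoate | C=C1C[C@H](OC(=O)c2ccc(O[Si](C)(C)C(C)(C)C)c(OC)c2)[C@@H]2[C@](C)(CC[C@@]2(O)C(C)C)C[C@@H]1O[Si](CC)(CC)CC
A1 | alternative 1 | 6-[1-(tert-butyldimethylsilyloxy)ethenyl]-7-methyl-1,4-dioxaspiro[4.4]non-6-ene | C=C(O[Si](C)(C)C(C)(C)C)C1=C(C)CCC12OCCO2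
A2 | alternative 1 | methyl 3-(tert-butyldimethylsilyloxy)-2-diazobut-3-enoate | COC(=O)C(=[N+]=[N-])C(=C)O[Si](C)(C)C(C)(C)C
A3 | alternative 1 | bicyclic bis(silyl enol ether) with C8 methyl ester, C1 quaternary centre and C4 ketal | COC(=O)C1=C(O[Si](C)(C)C(C)(C)C)C[C@@]2(C)CCC3(OCCO3)C2=C(O[Si](C)(C)C(C)(C)C)C1
A4 | alternative 2 | 5-(tert-butyldimethylsilyloxy)-3-methylcyclohept-2-en-1-one (single enantiomer) | C1CC(=O)C=C(C)C[C@H]1O[Si](C)(C)C(C)(C)C
A5 | alternative 2 | trimethyl(4-methylpenta-1,2-dien-3-yl)silane | C=C=C(C(C)C)[Si](C)(C)C
A6 | alternative 2 | cis-fused bicyclo[5.3.0]decen-6-one with C3 trimethylsilyl, C4 isopropyl and C9 silyloxy groups | C1CC(=O)[C@H]2[C@](C)(CC([Si](C)(C)C)=C2C(C)C)C[C@H]1O[Si](C)(C)C(C)(C)C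
A7 | alternative 3 | (E)-4-isopropyl-1-methyl-4-(triethylsilyloxy)cyclodec-1(10)-ene-6,9-dione (daucane numbering kept) | C/C1=C\C(=O)CCC(=O)C[C@](O[Si](CC)(CC)CC)(C(C)C)CC1
A8 | alternative 3 | trans-fused 4-triethylsilyloxy bicyclo[5.3.0]decane-6,9-dione | O=C1CCC(=O)[C@@H]2[C@](C)(CC[C@@]2(O[Si](CC)(CC)CC)C(C)C)C1
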